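**Plan**

1. Numbering used (4,9-diazadodecane-1,12-diamine): N1–C1–C2–C3–N4–C5–C6–C7–C8–N9–C10–C11–C12–N12; N4 and N12 carry the dihydrocaffeoyl groups, N1 and N9 are free.
2. The retrosynthesis first removes five benzyl-type groups (four catechol O-benzyls and an N1-Cbz). It then cuts C8–N9 and C7–C8, sending C8 back to carbon monoxide, which leaves an N4-allyl amide and an N12-acylated 1,3-diaminopropane.
3. The enabling feature is the unbranched C5–C8 chain that joins the acylated N4 to the basic secondary N9. C5–C7 can therefore be an allyl group on N4, and C8 a carbonyl carbon that condenses with N9; each half already carries one catechol benzene ring as its bis(benzyl ether).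
4. The remaining cuts are N4–acyl and N4–C3 in the allyl half and N12–acyl in the amine half.
5. In the forward direction, dihydrocaffeic acid is perbenzylated and branched into the two halves. The chain is joined by hydroaminomethylation (C7–C8, then C8–N9), followed by one hydrogenolysis. No ring is formed at any stage.
6. The target has no stereocentre and no stereogenic double bond, so nothing has to be set.

Key step: step 6

Assumption: because kukoamine B is achiral, its constitution alone defines the single compound asked for; it is delivered as the free base drawn.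

**Route**

Step 1
Reactants: 1 3-(3,4-dihydroxyphenyl)propanoic acid
Product: 2 benzyl 3-[3,4-bis(benzyloxy)phenyl]propanoate
Conditions: BnBr (3.6 equiv), K2CO3 (4 equiv), DMF, 60 °C, N2
Reagents that add atoms: benzyl bromide, BrCc1ccccc1
Why: Williamson O-alkylation of both phenoxides together with carboxylate alkylation should give the tribenzyl compound in one operation; carbonate deprotonates all three acidic groups and exclusion of air prevents quinone formation.

Step 2
Reactants: 2 benzyl 3-[3,4-bis(benzyloxy)phenyl]propanoate
Product: 3 3-[3,4-bis(benzyloxy)phenyl]propanoic acid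
Conditions: LiOH·H2O, THF/MeOH/H2O, rt; then 1 M HCl
Reagents that add atoms: lithium hydroxide, [Li+].[OH-]
Why: Ester saponification (BAc2) should cleave only the benzyl ester, since aryl benzyl ethers are inert to hydroxide.

Step 3
Reactants: 4 allylamine; 5 benzyl (3-bromopropyl)carbamate
Product: 6 benzyl N-[3-(allylamino)propyl]carbamate
Conditions: 4 (8 equiv), K2CO3, MeCN, rt → 45 °C
Reagents that add atoms: none
Why: SN2 N-alkylation of a primary amine by a primary bromide; the large excess of volatile allylamine should hold the reaction at mono-alkylation and outrun cyclisation of the bromo carbamate.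

Step 4
Reactants: 3 3-[3,4-bis(benzyloxy)phenyl]propanoic acid; 6 benzyl N-[3-(allylamino)propyl]carbamate
Product: 8 N-allyl-N-[3-(Cbz-amino)propyl]-3-[3,4-bis(benzyloxy)phenyl]propanamide, via acyl imidazole 7 (not isolated)
Conditions: CDI (1.05 equiv), THF, rt until CO2 evolution ends; then 6, 50 °C
Reagents that add atoms: none
Why: CDI-mediated amidation; the N-acylimidazole should acylate the unhindered secondary amine, while the carbamate N–H is not nucleophilic enough to compete.

Step 5
Reactants: 2 benzyl 3-[3,4-bis(benzyloxy)phenyl]propanoate; 9 1,3-diaminopropane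
Product: 10 N-(3-aminopropyl)-3-[3,4-bis(benzyloxy)phenyl]propanamide
Conditions: neat 9 (15 equiv), 70 °C, N2
Reagents that add atoms: none
Why: Aminolysis of an unhindered ester by a neat primary diamine; the large excess of diamine should make the mono-amide the only product, and the benzyl ethers are untouched.

Step 6
Reactants: 8 N-allyl-N-[3-(Cbz-amino)propyl]-3-[3,4-bis(benzyloxy)phenyl]propanamide; 10 N-(3-aminopropyl)-3-[3,4-bis(benzyloxy)phenyl]propanamide
Product: 13 N1-Cbz-tetra-O-benzyl kukoamine B, via 4-amidobutanal 11 (not isolated), via aldimine 12 (not isolated)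
Conditions: [Rh(cod)2]BF4 (2 mol %), Xantphos (4 mol %), CO/H2 (1:5, 40 bar), 10 (1.5 equiv), toluene/MeOH (1:1), 110 °C
Reagents that add atoms: carbon monoxide, [C-]#[O+]
Why: A Xantphos-ligated Rh–H should add anti-Markovnikov to the terminal alkene of 8, and CO insertion followed by hydrogenolysis of the acyl should give the linear aldehyde 11 (C7–C8); 11 should condense with the NH2 of 10 to aldimine 12, which the same cationic Rh–H/H2 system should hydrogenate to the secondary amine (C8–N9). The closest known reaction type is the linear-selective Rh/bisphosphine hydroaminomethylation of terminal alkenes with primary amines, which has been applied to N-allyl amides and imides. No ring closes and no stereocentre is created. Linear over branched acyl formation, and hydroformylation over isomerisation to the enamide, are needed; the wide bite angle of Xantphos enforces the sterically preferred terminal Rh–alkyl and overrides any carbonyl-chelation bias of the tertiary amide. Only the NH2 of 10 can condense (N4 is a tertiary amide, N1 a carbamate, N12 a secondary amide), and the excess of 10 should suppress a second alkylation at N9. Benzyl ethers and the Cbz group are inert to homogeneous Rh–phosphine catalysts under hydrogen.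

Step 7
Reactants: 13 N1-Cbz-tetra-O-benzyl kukoamine B
Product: 14 kukoamine B
Conditions: H2 (3 bar), 20% Pd(OH)2/C, EtOH/AcOH (9:1), rt; filtration under Ar, then free-basing (NH3/MeOH, lyophilisation)
Reagents that add atoms: none
Why: Heterogeneous hydrogenolysis should cleave the four aryl benzyl ethers and the benzyl carbamate (with loss of CO2) in one operation; acetic acid keeps the amines protonated so they neither poison palladium nor undergo reductive alkylation, and the amides and arenes are not reduced at room temperature.

**Compound list**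

1 | 3-(3,4-dihydroxyphenyl)propanoic acid (dihydrocaffeic acid) | OC(=O)CCc1ccc(O)c(O)c1 | starting material
2 | benzyl 3-[3,4-bis(benzyloxy)phenyl]propanoate | O=C(OCc1ccccc1)CCc1ccc(OCc2ccccc2)c(OCc2ccccc2)c1 | intermediate
3 | 3-[3,4-bis(benzyloxy)phenyl]propanoic acid | OC(=O)CCc1ccc(OCc2ccccc2)c(OCc2ccccc2)c1 | intermediate
4 | allylamine (prop-2-en-1-amine) | C=CCN | starting material
5 | benzyl (3-bromopropyl)carbamate | O=C(NCCCBr)OCc1ccccc1 | starting material
6 | benzyl N-[3-(allylamino)propyl]carbamate | C=CCNCCCNC(=O)OCc1ccccc1 | intermediate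
7 | 1-{3-[3,4-bis(benzyloxy)phenyl]propanoyl}-1H-imidazole (acyl imidazole) | O=C(CCc1ccc(OCc2ccccc2)c(OCc2ccccc2)c1)n1ccnc1 | intermediate (not isolated)
8 | N-allyl-N-[3-(Cbz-amino)propyl]-3-[3,4-bis(benzyloxy)phenyl]propanamide | C=CCN(CCCNC(=O)OCc1ccccc1)C(=O)CCc1ccc(OCc2ccccc2)c(OCc2ccccc2)c1 | intermediate
9 | 1,3-diaminopropane | NCCCN | starting material
10 | N-(3-aminopropyl)-3-[3,4-bis(benzyloxy)phenyl]propanamide | NCCCNC(=O)CCc1ccc(OCc2ccccc2)c(OCc2ccccc2)c1 | intermediate
11 | N-[3-(Cbz-amino)propyl]-N-(4-oxobutyl)-3-[3,4-bis(benzyloxy)phenyl]propanamide (4-amidobutanal) | O=CCCCN(CCCNC(=O)OCc1ccccc1)C(=O)CCc1ccc(OCc2ccccc2)c(OCc2ccccc2)c1 | intermediate (not isolated)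
12 | aldimine of 11 with the primary amine of 10 (C8=N9) | O=C(OCc1ccccc1)NCCCN(CCCC=NCCCNC(=O)CCc1ccc(OCc2ccccc2)c(OCc2ccccc2)c1)C(=O)CCc1ccc(OCc2ccccc2)c(OCc2ccccc2)c1 | intermediate (not isolated)
13 | N1-Cbz-tetra-O-benzyl kukoamine B (N1-benzyloxycarbonyl-N4,N12-bis{3-[3,4-bis(benzyloxy)phenyl]propanoyl}spermine) | O=C(OCc1ccccc1)NCCCN(CCCCNCCCNC(=O)CCc1ccc(OCc2ccccc2)c(OCc2ccccc2)c1)C(=O)CCc1ccc(OCc2ccccc2)c(OCc2ccccc2)c1 | intermediate
14 | kukoamine B (N4,N12-bis[3-(3,4-dihydroxyphenyl)propanoyl]spermine) | NCCCN(CCCCNCCCNC(=O)CCc1ccc(O)c(O)c1)C(=O)CCc1ccc(O)c(O)c1 | target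

**Step count**

Total: 7 steps. Longest linear sequence: 5 steps (1, 2, 4, 6, 7).

**Steps most likely to fail, with fallbacks**

Step 6. Regiocontrol in the Rh–H addition may be lost, giving branched acyl, isomerisation to the enamide, or plain hydrogenation of the alkene under hydrogen-rich gas. Hydrogenation of the aldimine may also be slow, diverting it into enamine or aldol condensation or a second alkylation at N9. The fallback takes C5–C8 at the aldehyde oxidation level from a bought C4 amine instead of from CO; it sets out from 5 and returns at 13. Excess 4,4-diethoxybutan-1-amine (NCCCC(OCC)OCC, commercial) is alkylated with 5 (K2CO3, MeCN, 50 °C) to give benzyl N-{3-[(4,4-diethoxybutyl)amino]propyl}carbamate F1. Acylation of this with acyl imidazole 7 (from 3 and CDI, as in step 4) gives N-[3-(Cbz-amino)propyl]-N-(4,4-diethoxybutyl)-3-[3,4-bis(benzyloxy)phenyl]propanamide F2. Mild acid (1 M HCl, THF, rt) unmasks the 4-amidobutanal 11, now isolated. Reductive amination of 11 with 10 (NaBH(OAc)3, AcOH, 1,2-dichloroethane, rt) forms the same C8–N9 bond and rejoins the route at 13.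

Step 7. The five-fold hydrogenolysis may stall through binding of the polyamine to palladium, leaving partially benzylated material, and the catechols may oxidise in air during free-basing. The fallback sets out from 13 and returns at 14 by Lewis-acid dealkylation instead of hydrogenolysis: BBr3, CH2Cl2, −78 → 0 °C, then MeOH quench. This should cleave the four aryl benzyl ethers and the benzyl carbamate while leaving the amides intact. The amines are held as boron adducts and then as ammonium salts, so the benzyl bromide formed should not N-alkylate them; neutralisation under argon gives 14. No compound outside the list arises (F0).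

Step 3. A second alkylation of 6 by 5 may compete, as may intramolecular displacement of bromide by the carbamate carbonyl. The fallback is a Fukuyama sequence that sets out from 4 and returns at 6. Sulfonylation of 4 with 2-nitrobenzenesulfonyl chloride (O=S(=O)(Cl)c1ccccc1[N+](=O)[O-]; Et3N, CH2Cl2, 0 °C) gives N-allyl-2-nitrobenzenesulfonamide F3. Alkylation of its acidic N–H with 5 (K2CO3, DMF, 50 °C) can occur only once and gives benzyl N-{3-[allyl(2-nitrophenylsulfonyl)amino]propyl}carbamate F4. Thiolate-induced desulfonylation (PhSH, K2CO3, MeCN, rt) then releases 6 without touching the alkene or the Cbz group.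

**Further compounds**

F1 | step 6 | benzyl N-{3-[(4,4-diethoxybutyl)amino]propyl}carbamate | CCOC(CCCNCCCNC(=O)OCc1ccccc1)OCC
F2 | step 6 | N-[3-(Cbz-amino)propyl]-N-(4,4-diethoxybutyl)-3-[3,4-bis(benzyloxy)phenyl]propanamide | CCOC(CCCN(CCCNC(=O)OCc1ccccc1)C(=O)CCc1ccc(OCc2ccccc2)c(OCc2ccccc2)c1)OCC
F0 | step 7 | none | none
F3 | step 3 | N-allyl-2-nitrobenzenesulfonamide | C=CCNS(=O)(=O)c1ccccc1[N+](=O)[O-]
F4 | step 3 | benzyl N-{3-[allyl(2-nitrophenylsulfonyl)amino]propyl}carbamate | C=CCN(CCCNC(=O)OCc1ccccc1)S(=O)(=O)c1ccccc1[N+](=O)[O-]
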